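If a flask loses its starting material within minutes while coupling partner is in excess, the question is where that material went.

| flask | starting material | coupling partner | second substrate | remark | time |
|---|---|---|---|---|---|
| delta | 0.30 M | 0.33 M | 0.30 M | run made earlier |  |
| epsilon | 0.30 M | 0.33 M | 1.2 M | run made earlier |  |
| alpha | 0.30 M | 0.49 M | 0.60 M | run made earlier |  |
| flask | 0.30 M | 0.330 M | 0.600 M |  | 15 h |

| run | time / h | target / % | starting material / % |
|---|---|---|---|
| delta | 0.167 | 19.3 | 4.3 |
| delta | 0.417 | 18.8 | 2.1 |
| delta | 0.833 | 16.4 | 1.6 |
| delta | 2.00 | 14.1 | 1.7 |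
| delta | 4.00 | 6.1 | 0 |
| delta | 8.00 | 3.2 | 3.2 |
| delta | 20.0 | 1.1 | 0 |
| epsilon | 0.167 | 19.2 | 3.5 |
| epsilon | 0.417 | 20.1 | 4.5 |
| epsilon | 0.833 | 12.9 | 3.3 |
| epsilon | 2.00 | 6.9 | 3.4 |
| epsilon | 4.00 | 1.8 | 1.2 |
| epsilon | 8.00 | 1.0 | 1.6 |
| epsilon | 20.0 | 0 | 0 |
| alpha | 0.167 | 27.4 | 2.4 |
| alpha | 0.500 | 23.6 | 2.7 |
| alpha | 2.00 | 17.4 | 2.7 |
| alpha | 6.00 | 4.3 | 0.5 |
| alpha | 20.0 | 0.3 | 2.3 |

(scatter of a reading: 1 percentage point)

1. when, up to 15 h, the flask holds most target
2. the amount of target, in percent of the starting material charged, at that time



Here is the puzzle. The flask holds 1.10 coupling partner per starting material, enough for every molecule. Yet in the delta run, with the same two charges, nearly all the starting material has left by the first sample, and target reads 19.3 %.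

I suppose a second loss in which two starting material molecules meet, a self-condensation. Its rate is second order in starting material, while coupling is pseudo-first-order with partner held at its charge. So starting material concentration sets which route leads. Let r be its charge over c\*, and integrating gives a target share of ln(1+r)/r.

The first samples of delta and epsilon average 19.2 %, which gives r = 14.0. Then c\* = 0.0214 M. This is an effective value read off scattered readings: within this reckoning, with partner held at its charge, it is the concentration of starting material at which both routes would use it equally.

As a check, I scale c\* with partner for alpha, which gives r = 9.44 and a share of 24.8 %. That lies between the readings 27.4 % and 23.6 %.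

Second substrate barely moves the first readings, so I expect about 19.2 % for the flask, near 0.167 h. The forecast says 20.5 % at 0.2 h, slightly higher, on the ground that “The early plateau tracks the coupling partner”.

The flask gives 19.5 % at 0.222 h.

    starting material + coupling partner ⇌ target (K = 29.0 /M, k = 0.00880 /M/s)
    2 starting material → self-condensation product (k = 0.0430 /M/s)
    second substrate + coupling partner ⇌ second product (K = 35.0 /M, k = 4.90 × 10⁻⁴ /M/s)

In the flask at that time starting material stands at 3.12 % of its charge, or 0.00935 M, below my effective c\*. A neighbouring flask charges 0.075 M of starting material with the same partner, so r falls to 3.50 and the share I reckon is 43.0 %. Its simulated best is 41.9 %.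

The numbers in the tables are simulated on assumed constants; the scatter is artificial.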